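**Plan**
Cuts: O1–C2 (oxa-Michael), then O1–C8a and C4–C4a together (aryne insertion), C1'–C3 (aryllithium on oxalate), C3=CH2 (Wittig carbon, later C2), and C3'–C1'' (aryl–allyl coupling).
Enabling feature: in ring A, O1 (on C8a) and the acyl carbon C4 (on C4a) sit on adjacent carbons. C4a is flanked on its other side by the C5 oxygen, and C7 is oxygenated too. This is the 1,2-pattern a carboxylate leaves on a 3,5-dialkoxybenzyne.
Forward: geranyl acetate gives the hydrated, TES-protected allylic bromide, which is joined to lithiated resorcinol bis-MOM ether. A second lithiation, oxalate trapping, methylenation and hydrolysis give the ring B acrylic acid. Phloroglucinol gives the silylaryl triflate.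
Rings A and B are bought as arenes and are joined in the aryne step with ring C still open. Ring C closes last by 6-endo-trig oxa-Michael addition.
Stereochemistry: the E alkene comes from geranyl acetate. C3 forms racemic and is set as S by Noyori–Ikariya transfer hydrogenation under dynamic kinetic resolution, then kept through Dess–Martin oxidation and mild acid unmasking.

Key step: step 14

Remark: the SMILES is read as 3S at the only stereocentre and E at the side-chain alkene. Isoflavanone numbering is used (O1, C2–C4, C4a–C8a, ring B primed). R stands for (2E)-3,7-dimethyl-7-(triethylsilyloxy)oct-2-en-1-yl.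

**Step 1**
Reactants: 1 phloroglucinol
Product: 2 3,5-bis(methoxymethoxy)phenol
Conditions: MOMCl (2.0 equiv), i-Pr2NEt (2.2 equiv), DMF, 0 °C → rt
Reagents that add atoms: chloromethyl methyl ether (MOMCl), COCCl
Why: Williamson-type O-alkylation with a hard electrophile should make the bis-ether the main part of a statistical mixture, from which the mono- and tris-ethers are removed by chromatography.

**Step 2**
Reactants: 2 3,5-bis(methoxymethoxy)phenol
Product: 3 2-bromo-3,5-bis(methoxymethoxy)phenol
Conditions: NBS (1.0 equiv), i-Pr2NH (10 mol %), CH2Cl2, −40 → 0 °C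
Reagents that add atoms: N-bromosuccinimide, O=C1CCC(=O)N1Br
Why: Amine-catalysed ortho-selective electrophilic bromination of a phenol should favour the two equivalent positions next to the free OH, which are less crowded than the site between the two MOM ethers.

**Step 3**
Reactants: 3 2-bromo-3,5-bis(methoxymethoxy)phenol
Product: 4 [2-bromo-3,5-bis(methoxymethoxy)phenoxy]trimethylsilane
Conditions: HMDS, THF, 65 °C; evaporation
Reagents that add atoms: hexamethyldisilazane, C[Si](C)(C)N[Si](C)(C)C
Why: O-silylation of the phenol with HMDS needs no added base and is the usual prelude to a retro-Brook shift.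

**Step 4**
Reactants: 4 [2-bromo-3,5-bis(methoxymethoxy)phenoxy]trimethylsilane
Product: 6 3,5-bis(methoxymethoxy)-2-(trimethylsilyl)phenyl trifluoromethanesulfonate, via lithium 2-silylphenoxide 5 (not isolated)
Conditions: n-BuLi, THF, −78 °C; then Tf2O, −78 °C
Reagents that add atoms: trifluoromethanesulfonic anhydride, O=S(=O)(OS(=O)(=O)C(F)(F)F)C(F)(F)F
Why: Bromine–lithium exchange sets off a retro-Brook 1,3 O-to-C silyl shift to phenoxide 5, which Tf2O traps on oxygen, the established entry to ortho-silylaryl triflates.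

**Step 5**
Reactants: 7 geranyl acetate
Product: 9 (2E)-7-hydroxy-3,7-dimethyloct-2-en-1-yl acetate, via 6-acetoxymercurio-7-hydroxy adduct 8 (not isolated)
Conditions: Hg(OAc)2, THF–H2O, rt; then NaBH4, aq NaOH, 0 °C, short contact
Reagents that add atoms: water, O
Why: In this oxymercuration–demercuration (Markovnikov hydration) the electrophilic divalent mercury salt picks the electron-rich 6,7-alkene over the 2,3-alkene deactivated by the allylic acetate, so the E geometry is untouched.

**Step 6**
Reactants: 9 (2E)-7-hydroxy-3,7-dimethyloct-2-en-1-yl acetate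
Product: 10 (2E)-3,7-dimethyl-7-(triethylsilyloxy)oct-2-en-1-yl acetate
Conditions: TESOTf, 2,6-lutidine, CH2Cl2, −78 → 0 °C
Reagents that add atoms: triethylsilyl trifluoromethanesulfonate, CC[Si](CC)(CC)OS(=O)(=O)C(F)(F)F
Why: Silyl triflate silylation is the standard way to cap a hindered tertiary alcohol, and the resulting shielded TES ether resists base, organolithiums and sparingly soluble fluoride yet falls to dilute acid.

**Step 7**
Reactants: 10 (2E)-3,7-dimethyl-7-(triethylsilyloxy)oct-2-en-1-yl acetate
Product: 11 (2E)-3,7-dimethyl-7-(triethylsilyloxy)oct-2-en-1-ol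
Conditions: K2CO3 (0.2 equiv), MeOH, 0 °C → rt
Reagents that add atoms: none
Why: Base-catalysed transesterification (Zemplén-type methanolysis) frees the primary allylic alcohol and leaves the tertiary silyl ether alone.

**Step 8**
Reactants: 11 (2E)-3,7-dimethyl-7-(triethylsilyloxy)oct-2-en-1-ol
Product: 13 [(6E)-8-bromo-2,6-dimethyloct-6-en-2-yl]oxy(triethyl)silane, via allylic mesylate 12 (not isolated)
Conditions: MsCl, Et3N, THF, −40 °C; then LiBr, THF, 0 °C; used crude
Reagents that add atoms: lithium bromide, [Li+].[Br-]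
Why: Mesylation followed by SN2 displacement with bromide works under non-acidic conditions, which preserve the TES ether and the E alkene without allylic transposition.

**Step 9**
Reactants: 14 resorcinol
Product: 15 1,3-bis(methoxymethoxy)benzene
Conditions: NaH, MOMCl, DMF, 0 °C → rt
Reagents that add atoms: chloromethyl methyl ether (MOMCl), COCCl
Why: This is a Williamson ether synthesis on both phenoxides, and it installs the groups that later direct both lithiations.

**Step 10**
Reactants: 15 1,3-bis(methoxymethoxy)benzene; 13 [(6E)-8-bromo-2,6-dimethyloct-6-en-2-yl]oxy(triethyl)silane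
Product: 17 2-R-1,3-bis(methoxymethoxy)benzene, via 2-lithio-1,3-bis(methoxymethoxy)benzene 16 (not isolated)
Conditions: n-BuLi, THF, 0 °C → rt; CuBr·SMe2 (10 mol %), then 13, −78 °C → rt
Reagents that add atoms: none
Why: Directed ortho-metalation occurs at the carbon flanked by both MOM ethers, and copper-catalysed SN2 allylation of 16 with the primary allylic bromide, the usual route to 2-prenyl and 2-geranyl resorcinols, keeps the E geometry.

**Step 11**
Reactants: 17 2-R-1,3-bis(methoxymethoxy)benzene
Product: 19 ethyl 2-[3-R-2,4-bis(methoxymethoxy)phenyl]-2-oxoacetate, via 4-lithiated arene 18 (not isolated)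
Conditions: s-BuLi, TMEDA, THF, −78 °C; cannulated into (CO2Et)2 (3 equiv), THF, −78 °C
Reagents that add atoms: diethyl oxalate, CCOC(=O)C(=O)OCC
Why: In this second directed ortho-metalation, pre-complexation of s-BuLi to a MOM ether should steer kinetic deprotonation to the ring C–H beside it and not to the benzylic-allylic CH2, and inverse addition to excess oxalate stops the acylation at the α-keto ester.

**Step 12**
Reactants: 19 ethyl 2-[3-R-2,4-bis(methoxymethoxy)phenyl]-2-oxoacetate
Product: 20 ethyl 2-[3-R-2,4-bis(methoxymethoxy)phenyl]prop-2-enoate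
Conditions: MePPh3Br (1.1 equiv), KOt-Bu (1.1 equiv), THF, 0 °C; then 19, 0 °C → rt
Reagents that add atoms: methyltriphenylphosphonium bromide, C[P+](c1ccccc1)(c1ccccc1)c1ccccc1.[Br-]
Why: In this Wittig methylenation the small non-stabilised ylide attacks the ketone carbonyl of the α-keto ester, far more electrophilic than the ester, a known route to 2-arylacrylates.

**Step 13**
Reactants: 20 ethyl 2-[3-R-2,4-bis(methoxymethoxy)phenyl]prop-2-enoate
Product: 21 2-[3-R-2,4-bis(methoxymethoxy)phenyl]prop-2-enoic acid
Conditions: LiOH, THF–H2O, rt; then 0.5 M HCl to pH 4, 0 °C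
Reagents that add atoms: lithium hydroxide, [Li+].[OH-]
Why: Saponification without an alcohol cosolvent avoids alkoxide conjugate addition, and the brief cold acidification leaves the MOM and TES groups intact.

**Step 14**
Reactants: 21 2-[3-R-2,4-bis(methoxymethoxy)phenyl]prop-2-enoic acid; 6 3,5-bis(methoxymethoxy)-2-(trimethylsilyl)phenyl trifluoromethanesulfonate
Product: 25 1-[2-hydroxy-4,6-bis(methoxymethoxy)phenyl]-2-[3-R-2,4-bis(methoxymethoxy)phenyl]prop-2-en-1-one, via caesium carboxylate 22 (not isolated), via 3,5-bis(methoxymethoxy)benzyne 23 (not isolated), via ortho-acyloxyaryl anion 24 (not isolated)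
Conditions: 6 (1.5 equiv), CsF (4 equiv), THF, 125 °C, sealed tube
Reagents that add atoms: none
Why: Fluoride removes the silyl group of 6 and triflate leaves to give aryne 23, while CsF turns 21 into carboxylate 22 and parks the proton as bifluoride. The carboxylate oxygen adds to the aryne carbon remote from the flanking MOM ether (future C8a), because the inductive pull of that ether distorts the triple bond and stabilises charge on the neighbouring carbon (future C4a), so anion 24 has the acyloxy group on one side and the future C5 oxygen on the other. Anion 24 attacks its own ester carbonyl through a four-membered tetrahedral array that collapses to the ortho-acyl phenoxide, an anionic-Fries-type 1,3 O-to-C acyl shift that completes the O–C8a and C4–C4a bonds, and reprotonation gives 25. The closest known reaction type is the fluoride-induced insertion of arynes into the C–O bond of carboxylic acids in hot THF, documented for α,β-unsaturated acids and for 3-alkoxyarynes. The step itself closes no ring and creates no stereocentre, and whatever part of 25 cyclises further in the warm basic medium is already the product of step 15 and is carried along. The selectivities needed are regiochemistry (secured by the alkoxy group next to the aryne), acyl shift over protonation (secured by hot THF, a poor proton donor, in place of MeCN) and survival of the side chain (the tertiary TES ether is shielded and CsF is barely soluble in THF).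

**Step 15**
Reactants: 25 1-[2-hydroxy-4,6-bis(methoxymethoxy)phenyl]-2-[3-R-2,4-bis(methoxymethoxy)phenyl]prop-2-en-1-one
Product: 26 rac-3-[3-R-2,4-bis(methoxymethoxy)phenyl]-5,7-bis(methoxymethoxy)chroman-4-one
Conditions: K2CO3 (0.2 equiv), EtOH–THF, rt
Reagents that add atoms: none
Why: Intramolecular 6-endo-trig oxa-Michael addition of the phenoxide to the 1-arylvinyl ketone is the closure at work in the methylenation route from deoxybenzoins to isoflavanones, and C3 arises racemic by unselective enolate protonation, which is intended.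

**Step 16**
Reactants: 26 rac-3-[3-R-2,4-bis(methoxymethoxy)phenyl]-5,7-bis(methoxymethoxy)chroman-4-one
Product: 27 (3S,4S)-3-[3-R-2,4-bis(methoxymethoxy)phenyl]-5,7-bis(methoxymethoxy)chroman-4-ol (3,4-cis)
Conditions: RuCl(p-cymene)[(S,S)-TsDPEN] (2 mol %), HCO2H (5 equiv), Et3N (8 equiv), EtOAc, 40 °C
Reagents that add atoms: none
Why: In this Noyori–Ikariya asymmetric transfer hydrogenation with dynamic kinetic resolution, known for isoflavanones, Et3N equilibrates C3 through the enol, the (S,S)-catalyst delivers hydride to the C4 face that gives the 4S benzylic alcohol (as with simple aryl ketones and chromanones), and it reacts faster with the 3S ketone, whose aryl group lies away from the incoming hydride, so the cis-(3S,4S) alcohol should result.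

**Step 17**
Reactants: 27 (3S,4S)-3-[3-R-2,4-bis(methoxymethoxy)phenyl]-5,7-bis(methoxymethoxy)chroman-4-ol
Product: 28 (3S)-3-[3-R-2,4-bis(methoxymethoxy)phenyl]-5,7-bis(methoxymethoxy)chroman-4-one
Conditions: Dess–Martin periodinane, NaHCO3, CH2Cl2, 0 °C → rt
Reagents that add atoms: none
Why: Buffered Dess–Martin oxidation restores the ketone under nearly neutral conditions, so C3 is not enolised, the acid-labile benzylic alcohol does not ionise, and only the auxiliary C4 stereocentre is erased.

**Step 18**
Reactants: 28 (3S)-3-[3-R-2,4-bis(methoxymethoxy)phenyl]-5,7-bis(methoxymethoxy)chroman-4-one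
Product: 29 (3S)-3-{2,4-dihydroxy-3-[(2E)-7-hydroxy-3,7-dimethyloct-2-en-1-yl]phenyl}-5,7-dihydroxychroman-4-one (CNP0420575.1)
Conditions: 1.25 M HCl in MeOH, 0 °C → rt
Reagents that add atoms: none
Why: Acid-catalysed transacetalisation of the four aryl MOM ethers and methanolysis of the TES ether run in one operation, and dilute acid at or below room temperature should keep C3 enolisation, phenol-to-alkene cyclisation and ionisation of the tertiary alcohol slow.

**Compound list**
1 | phloroglucinol | Oc1cc(O)cc(O)c1 | starting material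
2 | 3,5-bis(methoxymethoxy)phenol | COCOc1cc(O)cc(OCOC)c1 | intermediate
3 | 2-bromo-3,5-bis(methoxymethoxy)phenol | COCOc1cc(O)c(Br)c(OCOC)c1 | intermediate
4 | [2-bromo-3,5-bis(methoxymethoxy)phenoxy]trimethylsilane | COCOc1cc(O[Si](C)(C)C)c(Br)c(OCOC)c1 | intermediate
5 | lithium 3,5-bis(methoxymethoxy)-2-(trimethylsilyl)phenoxide | [Li+].[O-]c1cc(OCOC)cc(OCOC)c1[Si](C)(C)C | intermediate
6 | 3,5-bis(methoxymethoxy)-2-(trimethylsilyl)phenyl trifluoromethanesulfonate | COCOc1cc(OCOC)c([Si](C)(C)C)c(OS(=O)(=O)C(F)(F)F)c1 | intermediate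
7 | geranyl acetate | CC(=O)OC/C=C(\C)CCC=C(C)C | starting material
8 | (2E)-6-(acetoxymercurio)-7-hydroxy-3,7-dimethyloct-2-en-1-yl acetate (racemic at C6) | CC(=O)OC/C=C(\C)CCC([Hg]OC(C)=O)C(C)(C)O | intermediate
9 | (2E)-7-hydroxy-3,7-dimethyloct-2-en-1-yl acetate | CC(=O)OC/C=C(\C)CCCC(C)(C)O | intermediate
10 | (2E)-3,7-dimethyl-7-(triethylsilyloxy)oct-2-en-1-yl acetate | CC(=O)OC/C=C(\C)CCCC(C)(C)O[Si](CC)(CC)CC | intermediate
11 | (2E)-3,7-dimethyl-7-(triethylsilyloxy)oct-2-en-1-ol | OC/C=C(\C)CCCC(C)(C)O[Si](CC)(CC)CC | intermediate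
12 | (2E)-3,7-dimethyl-7-(triethylsilyloxy)oct-2-en-1-yl methanesulfonate | CS(=O)(=O)OC/C=C(\C)CCCC(C)(C)O[Si](CC)(CC)CC | intermediate
13 | [(6E)-8-bromo-2,6-dimethyloct-6-en-2-yl]oxy(triethyl)silane | BrC/C=C(\C)CCCC(C)(C)O[Si](CC)(CC)CC | intermediate
14 | resorcinol | Oc1cccc(O)c1 | starting material
15 | 1,3-bis(methoxymethoxy)benzene | COCOc1cccc(OCOC)c1 | intermediate
16 | [2,6-bis(methoxymethoxy)phenyl]lithium | [Li]c1c(OCOC)cccc1OCOC | intermediate
17 | 2-R-1,3-bis(methoxymethoxy)benzene | COCOc1cccc(OCOC)c1C/C=C(\C)CCCC(C)(C)O[Si](CC)(CC)CC | intermediate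
18 | [3-R-2,4-bis(methoxymethoxy)phenyl]lithium | [Li]c1ccc(OCOC)c(C/C=C(\C)CCCC(C)(C)O[Si](CC)(CC)CC)c1OCOC | intermediate
19 | ethyl 2-[3-R-2,4-bis(methoxymethoxy)phenyl]-2-oxoacetate | CCOC(=O)C(=O)c1ccc(OCOC)c(C/C=C(\C)CCCC(C)(C)O[Si](CC)(CC)CC)c1OCOC | intermediate
20 | ethyl 2-[3-R-2,4-bis(methoxymethoxy)phenyl]prop-2-enoate | C=C(C(=O)OCC)c1ccc(OCOC)c(C/C=C(\C)CCCC(C)(C)O[Si](CC)(CC)CC)c1OCOC | intermediate
21 | 2-[3-R-2,4-bis(methoxymethoxy)phenyl]prop-2-enoic acid | C=C(C(=O)O)c1ccc(OCOC)c(C/C=C(\C)CCCC(C)(C)O[Si](CC)(CC)CC)c1OCOC | intermediate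
22 | caesium 2-[3-R-2,4-bis(methoxymethoxy)phenyl]prop-2-enoate | [Cs+].C=C(C(=O)[O-])c1ccc(OCOC)c(C/C=C(\C)CCCC(C)(C)O[Si](CC)(CC)CC)c1OCOC | intermediate
23 | 3,5-bis(methoxymethoxy)benzyne | COCOC1=CC(OCOC)=CC#C1 | intermediate
24 | caesium 2-{2-[3-R-2,4-bis(methoxymethoxy)phenyl]prop-2-enoyloxy}-4,6-bis(methoxymethoxy)phenide | [Cs+].C=C(C(=O)Oc1cc(OCOC)cc(OCOC)[c-]1)c1ccc(OCOC)c(C/C=C(\C)CCCC(C)(C)O[Si](CC)(CC)CC)c1OCOC | intermediate
25 | 1-[2-hydroxy-4,6-bis(methoxymethoxy)phenyl]-2-[3-R-2,4-bis(methoxymethoxy)phenyl]prop-2-en-1-one | C=C(C(=O)c1c(O)cc(OCOC)cc1OCOC)c1ccc(OCOC)c(C/C=C(\C)CCCC(C)(C)O[Si](CC)(CC)CC)c1OCOC | intermediate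
26 | rac-3-[3-R-2,4-bis(methoxymethoxy)phenyl]-5,7-bis(methoxymethoxy)chroman-4-one | C/C(=C\Cc1c(OCOC)ccc(C2COc3cc(OCOC)cc(OCOC)c3C2=O)c1OCOC)CCCC(C)(C)O[Si](CC)(CC)CC | intermediate
27 | (3S,4S)-3-[3-R-2,4-bis(methoxymethoxy)phenyl]-5,7-bis(methoxymethoxy)chroman-4-ol | C/C(=C\Cc1c(OCOC)ccc([C@H]2COc3cc(OCOC)cc(OCOC)c3[C@H]2O)c1OCOC)CCCC(C)(C)O[Si](CC)(CC)CC | intermediate
28 | (3S)-3-[3-R-2,4-bis(methoxymethoxy)phenyl]-5,7-bis(methoxymethoxy)chroman-4-one | C/C(=C\Cc1c(OCOC)ccc([C@H]2COc3cc(OCOC)cc(OCOC)c3C2=O)c1OCOC)CCCC(C)(C)O[Si](CC)(CC)CC | intermediate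
29 | (3S)-3-{2,4-dihydroxy-3-[(2E)-7-hydroxy-3,7-dimethyloct-2-en-1-yl]phenyl}-5,7-dihydroxychroman-4-one | C/C(=C\Cc1c(O)ccc([C@H]2COc3cc(O)cc(O)c3C2=O)c1O)CCCC(C)(C)O | target

**Step count**
Total steps: 18.
Longest linear sequence: 13 steps (7 to 29 through steps 5–8 and 10–18).

**Steps most likely to fail**

Step 14. The aryl anion may pick up a proton before the acyl shift, which amounts to plain O-arylation. The acrylate may also add to itself at 125 °C, the product phenoxide may be arylated again, or fluoride may strip the silyl ether. The fallback generates the same kind of ortho-acyloxy aryl anion cold, with no proton source and no fluoride. It sets out from bromophenol 3 and acid 21. Steglich esterification (EDC·HCl, DMAP, CH2Cl2, 0 °C) should give 2-bromo-3,5-bis(methoxymethoxy)phenyl 2-[3-R-2,4-bis(methoxymethoxy)phenyl]prop-2-enoate F1. Treatment with t-BuLi (2 equiv) in THF–Et2O–pentane at −100 °C brings about bromine–lithium exchange, which sets off the anionic ortho-Fries acyl shift. An aqueous quench returns to the route at 25.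

Step 16. Hydride transfer may be slow, because the ketone is electron-rich and is hemmed in by the 5-MOM ether and the ortho-substituted ring B. Racemisation may then fail to outrun reduction, facial discrimination may be poor, or the product alcohol may ionise in the formate medium. The fallback sets C3 by enantioselective protonation and needs no alcohol stage. It sets out from 26. Enolisation with KN(SiMe3)2 and O-acylation with allyl chloroformate (THF, −78 °C) should give allyl 3-[3-R-2,4-bis(methoxymethoxy)phenyl]-5,7-bis(methoxymethoxy)-2H-chromen-4-yl carbonate F2. Decarboxylative asymmetric protonation follows with Pd2(dba)3, a t-Bu-PHOX ligand and Meldrum's acid in 1,4-dioxane at 40 °C, a reaction type known for isoflavanone enolate precursors. The ligand antipode is chosen in a trial run so that the S ketone results. The sequence returns to the route at 28, and steps 16 and 17 drop out.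

Step 18. Acid-catalysed enolisation may erode the C3 configuration. A freed ring B phenol may add to the trisubstituted alkene, or the tertiary alcohol may ionise during the time the last MOM ethers need. The fallback replaces the single protic solvolysis by a two-stage aprotic unmasking. It sets out from 28. Me2BBr (6 equiv) in CH2Cl2 at −78 °C should convert the four aryl MOM ethers into (3S)-3-[3-R-2,4-bis(bromomethoxy)phenyl]-5,7-bis(bromomethoxy)chroman-4-one F3. Pouring this into cold pH 7 sodium phosphate buffer–THF hydrolyses it to (3S)-3-[3-R-2,4-dihydroxyphenyl]-5,7-dihydroxychroman-4-one F4. HF·pyridine buffered with pyridine in THF at 0 °C then removes the silyl group and returns to the route at 29.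

**Further compounds**
F1 | step 14 | 2-bromo-3,5-bis(methoxymethoxy)phenyl 2-[3-R-2,4-bis(methoxymethoxy)phenyl]prop-2-enoate | C=C(C(=O)Oc1cc(OCOC)cc(OCOC)c1Br)c1ccc(OCOC)c(C/C=C(\C)CCCC(C)(C)O[Si](CC)(CC)CC)c1OCOC
F2 | step 16 | allyl 3-[3-R-2,4-bis(methoxymethoxy)phenyl]-5,7-bis(methoxymethoxy)-2H-chromen-4-yl carbonate | C=CCOC(=O)OC1=C(COc2cc(OCOC)cc(OCOC)c12)c1ccc(OCOC)c(C/C=C(\C)CCCC(C)(C)O[Si](CC)(CC)CC)c1OCOC
F3 | step 18 | (3S)-3-[3-R-2,4-bis(bromomethoxy)phenyl]-5,7-bis(bromomethoxy)chroman-4-one | C/C(=C\Cc1c(OCBr)ccc([C@H]2COc3cc(OCBr)cc(OCBr)c3C2=O)c1OCBr)CCCC(C)(C)O[Si](CC)(CC)CC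
F4 | step 18 | (3S)-3-[3-R-2,4-dihydroxyphenyl]-5,7-dihydroxychroman-4-one | C/C(=C\Cc1c(O)ccc([C@H]2COc3cc(O)cc(O)c3C2=O)c1O)CCCC(C)(C)O[Si](CC)(CC)CC
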